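The ratio of substrate standing in the flask to substrate fed per hour is a time. Read from ochre at 5.00 h and 8.00 h and from red at 8.00 h and 12.0 h, with a scatter of 2 percentage points on each reading, it came to 1.20 h. I called it the hold-up time, the mean stay of substrate under a starved feed at quasi-steady state.

| flask | substrate | gas | remark | time |
|---|---|---|---|---|
| ochre | 0.54 M (fed, over 12 h) | 200 mM (held) | run made earlier |  |
| red | 1.2 M (fed, over 12 h) | 200 mM (held) | run made earlier |  |
| epsilon | 0.80 M (fed, over 12 h) | 200 mM (held) |  | 40 h |
| theta | 0.80 M (fed, over 20 h) | 200 mM (held) |  | 40 h |
| delta | 0.80 M (fed, over 30 h) | 200 mM (held) |  | 40 h |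

| run | time / h | target / % | substrate / % |
|---|---|---|---|
| ochre | 2.00 | 0 | 4 |
| ochre | 3.00 | 3 | 13 |
| ochre | 5.00 | 2 | 11 |
| ochre | 8.00 | 5 | 7 |
| ochre | 15.0 | 18 | 1 |
| ochre | 25.0 | 26 | 5 |
| red | 4.00 | 2 | 7 |
| red | 8.00 | 8 | 10 |
| red | 12.0 | 12 | 12 |
| red | 15.0 | 18 | 0 |
| red | 20.0 | 18 | 0 |
| red | 25.0 | 21 | 5 |

(scatter of a reading: 2 percentage points)

- at the start none of the gas is in solution
- "hardly changes" means that all values lie within two and a half points (for a concentration: within two and a half percent of the largest)
- percentages count the whole charge, also what has not yet gone in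

1. amount of target at the end, in percent of the substrate charged for epsilon, theta, delta, in this order
2. the shape of the row from first to last (rises, then falls / rises all the way / falls, then rises / falls all the way / hardly changes)

I set the other times against it, in powers of ten above the hold-up time:

feeds of epsilon, theta, delta: 1.00, 1.22, 1.40

whole run: 1.52

The last rung, the drain of the unread stock, needs a word. In red at 12.0 h, 76.0% of the charge was neither substrate nor target. Dividing the unread stock at 25.0 h by the gain of target per hour since about 15.0 h, ochre and red averaged, gave a drain time of 130 h, a rough reading from scattered points, which lay 2.03 powers of ten above the hold-up time.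

The shortest feed, in epsilon, lasted ten times the hold-up time, so I took substrate in epsilon, theta and delta to sit at a level that follows the feed:

[substrate] at the end of the feed = hold-up time / dosing time: 10.0%, 6.00%, 4.00%

The run was shorter than the drain, so I expected the unread stock still to be draining at the end. My reckoning gave these substrate levels and no figure for target.

The forecast gave 27%, 28.5% and 28%, a row that hardly changes: “Gain and lost time roughly cancel, so the row hardly changes.”

The flasks gave 23.3%, 23.2% and 22.4%, a row that hardly changes.

    substrate ⇌ intermediate A (K = 5.30, k = 0.00470 /min)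
    substrate ⇌ intermediate B (K = 39.0, k = 0.00710 /min)
    substrate + reagent → intermediate C (k = 0.0130 /M/min)
    intermediate B ⇌ intermediate D (K = 1.20, k = 0.00590 /min)
    reagent + intermediate C ⇌ intermediate E (K = 1.70 /M, k = 0.0110 /M/min)
    reagent + intermediate C → target (k = 0.0540 /M/min)
    2 substrate → self-condensation product (k = 0.00840 /M/min)
    gas ⇌ reagent, rate k8*(csat - [reagent]) (kL = 1.10 /min)

Reckoned from the substrate at the end of each feed, the hold-up time came to 1.23 h in epsilon, 1.38 h in theta and 1.52 h in delta, against my 1.20 h. In epsilon, when the feed ended at 12.0 h, substrate stood at 10.2%, and the flask held intermediate A 22.5%, intermediate B 23.0%, intermediate D 20.1% and target 13.2%. From then to 40.0 h, with reagent at 0.200 M and substrate down to 1.00%, target grew to 23.3% as intermediate A fell to 10.8% and intermediate D rose to 30.3%.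

The numbers in the tables stem from a simulated flask for substances that don't exist; scatter was added.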